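**Retrosynthetic overview**

1. Target ⇐ silyl ether cleavage ⇐ allylic C15 hydroxylation (SeO2) of the 8α-acyloxy elemanolide; oxidation comes after the ring-forming phase, as in the biosynthesis.
2. Elemanolide ⇐ one telescoped cascade from an acyclic ω-formyl allylic bromide of farnesane connectivity: CrCl2-mediated C6–C7 closure (the farnesyl C1–C10 bond of the germacrene cyclase), lactonisation onto O6, then Cope rearrangement of the (E,E)-germacranolide, which is never isolated; the single acyclic stereocentre C8 controls C5, C6, C7 and C10.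
3. Ring order: ten-membered carbocycle → γ-lactone → cyclohexane (by [3,3] contraction of the ten-membered ring).
4. Acyclic bromide ⇐ Baylis–Hillman reaction and SN2′ bromination of an α-acyloxy aldehyde; C8 and the complete ester side chain are installed together by an enamine-catalysed α-acyloxylation with the diacyl peroxide of O-silylated (R)-Roche acid.
5. α-Unsubstituted aldehyde ⇐ (2E,6E)-farnesyl acetate by terminal epoxidation and periodate cleavage.

Assumption: atom labels C1–C15 are germacrane/elemane labels (C6 bears the lactone oxygen, C8 the ester, C12 is the lactone carbonyl, C15 the hydroxymethyl carbon); two operations run in one flask without isolation count as one step.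

Abbreviation: RocO = (2R)-3-[(tert-butyldimethylsilyl)oxy]-2-methylpropanoyloxy.

**Route**

Step 1
Reactants: 1 (2E,6E)-farnesyl acetate
Product: 3 (2E,6E)-10,11-epoxyfarnesol, via bromohydrin acetate 2 (not isolated)
Conditions: NBS (1.1 equiv), THF/H2O 2:1, 0 °C; then K2CO3, MeOH, rt
Reagents that add atoms: water, O (epoxide oxygen); N-bromosuccinimide, O=C1CCC(=O)N1Br (bromine only in 2, lost again on ring closure)
Why: van Tamelen bromohydrin formation is selective for the terminal trisubstituted alkene (the 2,3-alkene is deactivated by the allylic acetate), and K2CO3 in methanol then closes the epoxide by intramolecular Williamson displacement while methanolysing the acetate; the racemic epoxide centre is destroyed in step 2.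

Step 2
Reactants: 3 (2E,6E)-10,11-epoxyfarnesol
Product: 4 (4E,8E)-10-hydroxy-4,8-dimethyldeca-4,8-dienal
Conditions: HIO4·2H2O (1.2 equiv), THF/Et2O, 0 °C, 30 min
Reagents that add atoms: periodic acid, OI(=O)(=O)=O (net source of one carbonyl oxygen, relayed through water)
Why: periodic acid hydrates the epoxide and cleaves the resulting glycol (Malaprade cleavage) in one pot, leaving the trisubstituted alkenes and the allylic alcohol untouched; no stereocentre is involved.

Step 3
Reactants: 5 methyl (R)-3-hydroxy-2-methylpropanoate ((R)-Roche ester)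
Product: 7 (R)-3-[(tert-butyldimethylsilyl)oxy]-2-methylpropanoic acid, via silyl ether methyl ester 6 (not isolated)
Conditions: TBSCl, imidazole, THF, 0 °C → rt; then LiOH, MeOH/H2O, 0 °C → rt; 1 M HCl to pH 4
Reagents that add atoms: tert-butyldimethylsilyl chloride, CC(C)(C)[Si](C)(C)Cl; LiOH, [Li+].[OH-] (one carboxyl oxygen)
Why: silyl ether formation followed by ester saponification; the stereocentre comes from the chiral pool and is not epimerised because the carboxylate formed under LiOH resists enolisation.

Step 4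
Reactants: 4 (4E,8E)-10-hydroxy-4,8-dimethyldeca-4,8-dienal and 7 (R)-3-[(tert-butyldimethylsilyl)oxy]-2-methylpropanoic acid
Product: 9 (2S,4E,8E)-10-hydroxy-4,8-dimethyl-1-oxodeca-4,8-dien-2-yl (2R)-3-[(tert-butyldimethylsilyl)oxy]-2-methylpropanoate, via diacyl peroxide 8 (not isolated)
Conditions: 7 (2.5 equiv), DCC (2.4 equiv), 50% aq. H2O2 (1.2 equiv), THF, −10 °C, 2 h; then 4 (1.0 equiv), (S)-2-(triphenylmethyl)pyrrolidine (10 mol%), hydroquinone (10 mol%), 0 °C, 12 h
Reagents that add atoms: hydrogen peroxide, OO
Why: Proposed new method: DCC couples 7 with H2O2 to the diacyl peroxide 8 in the cold (it is not isolated because α-branched diacyl peroxides are thermally labile), and the enamine of 4 with the trityl-shielded pyrrolidine attacks the O–O bond of 8 from its open face (SN2 at oxygen, carboxylate 7 leaves), so that iminium hydrolysis releases the (S)-α-acyloxy aldehyde with C8 and the whole ester in place; the closest known reaction is the amine-catalysed asymmetric α-benzoyloxylation of aldehydes with benzoyl peroxide, where the (S)-catalyst likewise gives the (S)-product, and the free alcohol and the alkenes are inert to a diacyl peroxide once all H2O2 is consumed.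

Step 5
Reactants: 9 α-acyloxy aldehyde and 10 methyl acrylate
Product: 11 methyl (4S,6E,10E)-3,12-dihydroxy-6,10-dimethyl-2-methylidene-4-RocO-dodeca-6,10-dienoate (both C3 epimers)
Conditions: DABCO (1.0 equiv), 10 (8 equiv), MeOH (2 equiv), 0 °C → rt, 24–36 h
Reagents that add atoms: none
Why: Morita–Baylis–Hillman reaction, fast because the α-acyloxy group activates the aldehyde, so the short exposure to weakly basic DABCO leaves C8 and the ester in place; the new carbinol centre forms as a mixture that is irrelevant because it becomes sp2 in step 7.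

Step 6
Reactants: 11 Baylis–Hillman diol
Product: 12 methyl (4S,6E,10E)-3-hydroxy-6,10-dimethyl-2-methylidene-12-oxo-4-RocO-dodeca-6,10-dienoate (both C3 epimers)
Conditions: TEMPO (10 mol%), PhI(OAc)2 (1.1 equiv), CH2Cl2, rt
Reagents that add atoms: none
Why: oxoammonium (TEMPO) oxidation is selective for the primary allylic alcohol over the hindered, electron-poor secondary Baylis–Hillman alcohol and gives the (E)-enal without isomerisation; no stereocentre is touched.

Step 7
Reactants: 12 hydroxy enal
Product: 13 methyl (2Z,4S,6E,10E)-2-(bromomethyl)-6,10-dimethyl-12-oxo-4-RocO-dodeca-2,6,10-trienoate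
Conditions: NBS (1.3 equiv), Me2S (1.5 equiv), CH2Cl2, −20 → 0 °C
Reagents that add atoms: N-bromosuccinimide, O=C1CCC(=O)N1Br
Why: Corey–Kim-type activation of the Baylis–Hillman alcohol as an alkoxysulfonium salt followed by SN2′ attack of bromide gives the conjugated (Z)-2-(bromomethyl)enoate, the thermodynamically preferred trisubstituted alkene; the carbinol centre is erased and C8 is untouched.

Step 8
Reactants: 13 ω-formyl allylic bromide
Product: 16 8α-RocO-elema-1,3,11(13)-trien-12,6α-olide (H-5α H-6β H-7α H-8β 10β-methyl), via hydroxy ester 14 (not isolated), via germacranolide 15 (not isolated)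
Conditions: CrCl2 (8 equiv), THF, rt, 13 added over 12 h (final 2 mM); filtration through Florisil; then o-xylene, BHT, 170 °C, 3 h, sealed tube
Reagents that add atoms: none
Why: Nozaki–Hiyama–Kishi-type intramolecular allylation closes C6–C7 through a chair transition state in which the equilibrating allylchromium places the C8 chain equatorial and the acyloxy group on the outside of the forming ring, giving the 6,7-trans adduct 14 that lactonises to 15, and heating then drives the Cope rearrangement of the crossed (E,E)-1,5-diene through a chair transition state that fixes H-5α and the 10β-methyl, as in the known costunolide to dehydrosaussurea lactone rearrangement; recovered 15 is re-heated because the rearrangement is an equilibrium.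

Step 9
Reactants: 16 elemanolide
Product: 17 15-hydroxy-8α-RocO-elema-1,3,11(13)-trien-12,6α-olide
Conditions: SeO2 (0.5 equiv), t-BuOOH (3 equiv), CH2Cl2, rt
Reagents that add atoms: tert-butyl hydroperoxide, CC(C)(C)OO (its oxygen is passed on by SeO2, O=[Se]=O, which is regenerated)
Why: SeO2 allylic hydroxylation (ene reaction then [2,3]-sigmatropic shift) occurs at the only electron-rich alkene that has allylic hydrogens, the isopropenyl group, and at its methyl rather than the hindered C5 methine, while the vinyl group has no allylic hydrogen and the α-methylene lactone is electron-poor; no stereocentre is formed.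

Step 10
Reactants: 17 silyl-protected target
Product: 18 target
Conditions: HF·pyridine, THF, 0 °C → rt
Reagents that add atoms: none
Why: fluoride cleaves the primary silyl ether (desilylation) under mildly acidic conditions that leave both esters, the allylic alcohol, the α-methylene lactone and all stereocentres untouched.

**Compound list**

1 | (2E,6E)-farnesyl acetate, (2E,6E)-3,7,11-trimethyldodeca-2,6,10-trien-1-yl acetate | CC(=O)OC/C=C(\C)CC/C=C(\C)CCC=C(C)C | starting material
2 | (2E,6E)-10-bromo-11-hydroxy-3,7,11-trimethyldodeca-2,6-dien-1-yl acetate (racemic at C10) | CC(=O)OC/C=C(\C)CC/C=C(\C)CCC(Br)C(C)(C)O | intermediate (not isolated)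
3 | (2E,6E)-10,11-epoxy-3,7,11-trimethyldodeca-2,6-dien-1-ol (racemic epoxide) | OC/C=C(\C)CC/C=C(\C)CCC1OC1(C)C | intermediate
4 | (4E,8E)-10-hydroxy-4,8-dimethyldeca-4,8-dienal | OC/C=C(\C)CC/C=C(\C)CCC=O | intermediate
5 | methyl (R)-3-hydroxy-2-methylpropanoate | COC(=O)[C@H](C)CO | starting material
6 | methyl (R)-3-[(tert-butyldimethylsilyl)oxy]-2-methylpropanoate | COC(=O)[C@H](C)CO[Si](C)(C)C(C)(C)C | intermediate (not isolated)
7 | (R)-3-[(tert-butyldimethylsilyl)oxy]-2-methylpropanoic acid | OC(=O)[C@H](C)CO[Si](C)(C)C(C)(C)C | intermediate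
8 | bis[(R)-3-[(tert-butyldimethylsilyl)oxy]-2-methylpropanoyl] peroxide | CC(C)(C)[Si](C)(C)OC[C@@H](C)C(=O)OOC(=O)[C@H](C)CO[Si](C)(C)C(C)(C)C | intermediate (not isolated)
9 | (2S,4E,8E)-10-hydroxy-4,8-dimethyl-1-oxodeca-4,8-dien-2-yl (2R)-3-[(tert-butyldimethylsilyl)oxy]-2-methylpropanoate | OC/C=C(\C)CC/C=C(\C)C[C@H](OC(=O)[C@H](C)CO[Si](C)(C)C(C)(C)C)C=O | intermediate
10 | methyl acrylate | C=CC(=O)OC | starting material
11 | methyl (4S,6E,10E)-3,12-dihydroxy-6,10-dimethyl-2-methylidene-4-RocO-dodeca-6,10-dienoate (C3 epimers) | OC/C=C(\C)CC/C=C(\C)C[C@H](OC(=O)[C@H](C)CO[Si](C)(C)C(C)(C)C)C(O)C(=C)C(=O)OC | intermediate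
12 | methyl (4S,6E,10E)-3-hydroxy-6,10-dimethyl-2-methylidene-12-oxo-4-RocO-dodeca-6,10-dienoate (C3 epimers) | O=C/C=C(\C)CC/C=C(\C)C[C@H](OC(=O)[C@H](C)CO[Si](C)(C)C(C)(C)C)C(O)C(=C)C(=O)OC | intermediate
13 | methyl (2Z,4S,6E,10E)-2-(bromomethyl)-6,10-dimethyl-12-oxo-4-RocO-dodeca-2,6,10-trienoate | O=C/C=C(\C)CC/C=C(\C)C[C@H](OC(=O)[C@H](C)CO[Si](C)(C)C(C)(C)C)/C=C(\CBr)C(=O)OC | intermediate
14 | methyl 6α-hydroxy-8α-RocO-germacra-1(10)E,4E,11(13)-trien-12-oate (H-6β, H-7α, H-8β; chromium alkoxide before work-up) | C/C1=C\CC/C(C)=C/[C@@H](O)[C@H](C(=C)C(=O)OC)[C@@H](OC(=O)[C@H](C)CO[Si](C)(C)C(C)(C)C)C1 | intermediate (not isolated)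
15 | 8α-RocO-germacra-1(10)E,4E,11(13)-trien-12,6α-olide (8α-acyloxycostunolide; H-6β, H-7α, H-8β) | C/C1=C\CC/C(C)=C/[C@H]2OC(=O)C(=C)[C@@H]2[C@@H](OC(=O)[C@H](C)CO[Si](C)(C)C(C)(C)C)C1 | intermediate (not isolated)
16 | 8α-RocO-elema-1,3,11(13)-trien-12,6α-olide (H-5α, H-6β, H-7α, H-8β, 10β-methyl, 10α-vinyl) | C=C[C@]1(C)C[C@H](OC(=O)[C@H](C)CO[Si](C)(C)C(C)(C)C)[C@H]2C(=C)C(=O)O[C@@H]2[C@H]1C(=C)C | intermediate
17 | 15-hydroxy-8α-RocO-elema-1,3,11(13)-trien-12,6α-olide (same ring configuration as 16) | C=C[C@]1(C)C[C@H](OC(=O)[C@H](C)CO[Si](C)(C)C(C)(C)C)[C@H]2C(=C)C(=O)O[C@@H]2[C@H]1C(=C)CO | intermediate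
18 | 15-hydroxy-8α-[(2R)-3-hydroxy-2-methylpropanoyloxy]elema-1,3,11(13)-trien-12,6α-olide, (3aR,4S,6S,7R,7aR)-6-ethenyl-7-(3-hydroxyprop-1-en-2-yl)-6-methyl-3-methylidene-2-oxooctahydro-1-benzofuran-4-yl (2R)-3-hydroxy-2-methylpropanoate | C=C[C@]1(C)C[C@H](OC(=O)[C@H](C)CO)[C@H]2C(=C)C(=O)O[C@@H]2[C@H]1C(=C)CO | target

**Step count**

Total: 10 steps. Longest linear sequence: 9 steps (1 → 3 → 4 → 9 → 11 → 12 → 13 → 16 → 17 → 18); the side-chain branch 5 → 7 joins at step 4.

**Three steps most likely to fail, with fallbacks**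

Step 8 (the cascade) is the riskiest. The allylchromium carries a δ-acyloxy group and may undergo 1,4-elimination to a diene, the facial control by C8 is untested, oligomerisation competes, and the Cope rearrangement is an equilibrium. The fallback sets out from 12 and generates the nucleophile by umpolung of a π-allyl complex instead of by halide reduction. Compound 12 is converted with ClCO2Me and pyridine (CH2Cl2, 0 °C) into the methyl carbonate F1. Pd(PPh3)4 (zerovalent palladium, 5 mol%) and InI (monovalent indium, 1.5 equiv) in THF at 2 mM ionise F1 and transmetalate it to an equilibrating allylindium that is far less prone to eliminate the neighbouring ester. This adds to the enal and lactonises to germacranolide 15, which is now isolated and purified. The fallback comes back to the route at 15; pure 15 is then heated as in the second stage of step 8 to give 16.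

Step 4 (α-acyloxylation with an aliphatic diacyl peroxide) is unprecedented and the peroxide is labile. The fallback sets out from 4 and builds the C8–O bond first and the ester second, by known reactions. D-Proline (20 mol%) and nitrosobenzene in DMSO, then NaBH4 in EtOH, give the anilinooxy diol F2 (D-proline delivers the 2S centre). Zn and AcOH in THF cleave the N–O bond to the triol F3. TESCl (2.1 equiv) and imidazole at −40 °C silylate the two primary alcohols to the bis(triethylsilyl) ether F4. Acid 7 with DCC and DMAP gives the ester F5. PPTS in MeOH at 0 °C removes both triethylsilyl groups to the diol F6, which is oxidised at once (TEMPO, PhI(OAc)2, 2.2 equiv) to the dialdehyde F7. The Baylis–Hillman reaction of F7 with 10 and DABCO takes place only at the α-acyloxy aldehyde (the β,β-disubstituted enal is inert). The fallback comes back to the route at 12.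

Step 9 (late allylic hydroxylation) may over-oxidise to the enal or give poor conversion on precious material. The fallback sets out from 16 and replaces C–H oxygenation by ene-type chlorination and substitution. Ca(OCl)2 with solid CO2 in CH2Cl2/H2O at 0 °C gives the allylic chloride F8 (reaction at the isopropenyl group only). HCO2Na with catalytic Bu4NI in DMF at 40 °C gives the formate F9. Dilute HCl in MeOH at 0 °C removes the formyl group and the silyl ether together. The fallback comes back to the route at 18.

**Further compounds**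

F1 | step 8 | methyl (4S,6E,10E)-3-[(methoxycarbonyl)oxy]-6,10-dimethyl-2-methylidene-12-oxo-4-RocO-dodeca-6,10-dienoate (C3 epimers) | O=C/C=C(\C)CC/C=C(\C)C[C@H](OC(=O)[C@H](C)CO[Si](C)(C)C(C)(C)C)C(OC(=O)OC)C(=C)C(=O)OC
F2 | step 4 | (2S,4E,8E)-2-(anilinooxy)-4,8-dimethyldeca-4,8-diene-1,10-diol | OC/C=C(\C)CC/C=C(\C)C[C@H](ONc1ccccc1)CO
F3 | step 4 | (2S,4E,8E)-4,8-dimethyldeca-4,8-diene-1,2,10-triol | OC/C=C(\C)CC/C=C(\C)C[C@H](O)CO
F4 | step 4 | (2S,4E,8E)-4,8-dimethyl-1,10-bis[(triethylsilyl)oxy]deca-4,8-dien-2-ol | CC[Si](CC)(CC)OC/C=C(\C)CC/C=C(\C)C[C@H](O)CO[Si](CC)(CC)CC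
F5 | step 4 | (2S,4E,8E)-4,8-dimethyl-1,10-bis[(triethylsilyl)oxy]deca-4,8-dien-2-yl (2R)-3-[(tert-butyldimethylsilyl)oxy]-2-methylpropanoate | CC[Si](CC)(CC)OC/C=C(\C)CC/C=C(\C)C[C@H](OC(=O)[C@H](C)CO[Si](C)(C)C(C)(C)C)CO[Si](CC)(CC)CC
F6 | step 4 | (2S,4E,8E)-1,10-dihydroxy-4,8-dimethyldeca-4,8-dien-2-yl (2R)-3-[(tert-butyldimethylsilyl)oxy]-2-methylpropanoate | OC/C=C(\C)CC/C=C(\C)C[C@H](OC(=O)[C@H](C)CO[Si](C)(C)C(C)(C)C)CO
F7 | step 4 | (2S,4E,8E)-4,8-dimethyl-1,10-dioxodeca-4,8-dien-2-yl (2R)-3-[(tert-butyldimethylsilyl)oxy]-2-methylpropanoate | O=C/C=C(\C)CC/C=C(\C)C[C@H](OC(=O)[C@H](C)CO[Si](C)(C)C(C)(C)C)C=O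
F8 | step 9 | 15-chloro-8α-RocO-elema-1,3,11(13)-trien-12,6α-olide | C=C[C@]1(C)C[C@H](OC(=O)[C@H](C)CO[Si](C)(C)C(C)(C)C)[C@H]2C(=C)C(=O)O[C@@H]2[C@H]1C(=C)CCl
F9 | step 9 | 15-formyloxy-8α-RocO-elema-1,3,11(13)-trien-12,6α-olide | C=C[C@]1(C)C[C@H](OC(=O)[C@H](C)CO[Si](C)(C)C(C)(C)C)[C@H]2C(=C)C(=O)O[C@@H]2[C@H]1C(=C)COC=O
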